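**Remarks.** The target is coelenterazine, 8-benzyl-2-(4-hydroxybenzyl)-6-(4-hydroxyphenyl)imidazo[1,2-a]pyrazin-3(7H)-one (the name in the task is misspelled), an achiral molecule. The descriptors used below, (R) at the arylglycine-derived carbon and (6R,8S) for the cis cyclisation product, agree with the SMILES strings; no structural correction was needed. Assumption: N-Boc-D-4-hydroxyphenylglycine and N-Fmoc-O-benzyl-L-tyrosine are taken as the commercial forms of the two amino acids.

## Structural features

Coelenterazine 16 is a fused bicycle in which a five-membered imidazolone ring and a six-membered 7H-pyrazine ring share the N4–C8a bond. The periphery carries a 4-hydroxybenzyl group on C2, a benzyl group on C8 and a 4-hydroxyphenyl group on C6; C5 is the only ring C–H. The molecule has no stereocentre. The sp3 centres that appear in the intermediates (C6 and C8, 1,3-related across N7, and the tyrosine-derived carbon) are all erased before the end. The fragile part is the electron-rich C2–C3(O)–N4 enol/amide unit together with the N7–H dihydropyrazine, which takes up oxygen at C2, fastest in base; the two phenols add to this sensitivity. The real difficulty is therefore to reach the correct oxidation level of the bicycle and to unmask the C3 oxygen only at the very end, under neutral and oxygen-free conditions. The key step exploits C8a. Once the C3 oxygen is fixed as an ether, the five-membered ring is an aromatic 1,4,5-trisubstituted imidazole whose only free carbon is the amidine carbon between N1 and N4. That carbon can be joined to C8 while N7–C8 forms, from an amine tethered to N4 through C5–C6.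

## Logic of the disconnections

**16 ⇒ 15.** The three O–CH2Ph bonds are cut (two phenols and the C3 enol oxygen). The reason is that the free enol and phenols make 16 air- and base-sensitive, so they should appear only in the last operation. The gain is that all earlier chemistry runs on a robust, fully aromatic ether. The forward step must remove three benzyl groups under neutral conditions without reducing the pyrazine ring.

**15 ⇒ 14.** No skeletal bond is cut; four hydrogens are returned to C5/C6 and N7/C8. This converts the aromatic pyrazine into a saturated ring with an N7–H amine and two sp3 carbons, which is what an amine-plus-aldehyde ring closure delivers. The forward step must remove four hydrogens without oxidising the two doubly activated benzylic methylene groups or the benzyl ethers.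

**14 ⇒ 11 + 12 (through 13).** N7–C8 and C8–C8a are cut together. This is the strategic cut: it removes the six-membered ring and the C8 substituent in one operation and leaves a monocyclic imidazole and a simple aldehyde. The forward step demands a nucleophilic C8a, hence the ether at the C3 oxygen, a free primary amine, and an acid regime that does not fully block the imidazole by N-protonation.

**11 ⇒ 10 ⇒ 9.** The N–carbamate bond and then the O–CH2Ph bond at the imidazole oxygen are cut. The aromatic alkoxy-imidazole is the locked enol form of imidazolone 9, so the ring can be built at the lactam oxidation level. The forward step demands alkylation on oxygen and not on C4 or N3; a hard sulfonate electrophile in a dipolar aprotic solvent is chosen for this reason, which is an improvement over a plain benzyl halide.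

**9 ⇒ 7 + 8.** The N1–C2 and C2=N3 bonds of the imidazolone are cut, which removes the one-carbon unit that later becomes C8a. The gain is an acyclic α-amino amide. The forward cyclocondensation may scramble the tyrosine-derived centre, which is acceptable because that carbon becomes sp2 in the next step.

**7 ⇒ 6 ⇒ 4 + 5.** The amide C–N bond is cut, giving a mono-protected 1,2-diamine and a protected tyrosine. The two carbamates must be orthogonal: the base-labile one on the tyrosine nitrogen is removed first, and the acid-labile one on the benzylic nitrogen survives until just before the key step.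

**4 ⇒ 3 ⇒ 2 ⇒ 1.** The CH2–N unit of 4 is traced back to a primary carboxamide (C=O reduced to CH2), the amide to a benzyl ester (ammonolysis), and the ester and aryl ether to the hydroxy acid 1 (double O-benzylation). The forward reduction must spare the carbamate and the benzyl ether. Any loss of configuration at the arylglycine centre is harmless.

## Other disconnections considered

**Alternative 1:** The cut is the N4–C8a amidine bond of the imidazolone.

- **Forward key step.** The acyclic dipeptide amide A2 already carries the ketal-protected 4-hydroxyphenacyl unit on its C-terminal amide nitrogen. Heating with a silylating dehydrating agent would make that nitrogen attack the phenylalanine carbonyl, with loss of water, to give imidazolone A1. Acid would then remove the carbamate and the ketal, the freed amine would condense with the aryl ketone (N7–C6), and prototropic shifts would lead to 16.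
- **In favour.** A2 comes from standard peptide couplings. The sequence is redox-neutral, so no dehydrogenation is needed. Cyclodehydration of N-acylamino amides to imidazolones is established chemistry.
- **Against.** The attacking nitrogen is a secondary amide nitrogen between two branched centres. Closure through oxygen and diketopiperazine formation compete. A1 and every later compound carry the enolisable imidazolone and free phenols, the air-sensitive functionality of 16.
- **Comparison.** On step economy the alternative is equal or slightly better, since it avoids the amide-reduction and dehydrogenation detour of steps 3 and 10. On mechanism it is better founded than step 9. On structure the chosen plan is better, because 10 to 15 are fully protected and 15 is a stable aromatic ether.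

**Alternative 2:** The cut is the N1=C8a bond.

- **Forward key step.** Azide A4, a pyrazinone acylated on the ring nitrogen by an α-azido acid, would be treated with a triarylphosphine. Loss of dinitrogen gives an iminophosphorane, which attacks the adjacent ring carbonyl with expulsion of the phosphine oxide to give the bis(aryl acetate) A3. Mild cleavage of the two acetates would give 16.
- **In favour.** Aza-Wittig closure onto imide-type carbonyls is known. The pyrazine ring is in place and aromatic from the start. No redox adjustment is needed and the conditions are neutral.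
- **Against.** Acylation of a pyrazin-2(1H)-one is ambident and normally occurs on oxygen. The N-acyl isomer is an imide-like acyl donor that water, the phosphine or a second iminophosphorane could cleave. The α-azido acyl chloride has an acidic α-hydrogen. The final deacetylation needs a nucleophile close to the base-sensitive 16.
- **Comparison.** The alternative is equal or better in step count and convergence, and its key step has better precedent than step 9. The uncertainty moves to the making and survival of A4, which is judged at least as uncertain as step 9. The chosen plan is better in keeping the enol masked until the last step.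

**Alternative 3:** The cuts are N1–C2, C2–C3 and C3–N4.

- **Forward key step.** The aminopyrazine A6 (coelenteramine), the aldehyde A7 (4-hydroxyphenylacetaldehyde) and the isocyanide A8 (tert-butyl isocyanide) would combine under Lewis-acid catalysis. Imine formation at the exocyclic amine, isocyanide addition and capture of the nitrilium ion by the ring nitrogen give A5.
- **In favour.** This is the shortest and most convergent plan. The reaction class is well established for 2-aminopyrazines, the pyrazine is aromatic throughout, and A6 is reachable in few steps.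
- **Against.** A5 carries nitrogen where 16 needs oxygen at C3. The tert-butyl group must be removed and the amino group exchanged for oxo through the 3-imino tautomer, for which no secure method is evident on this electron-rich substrate with free phenols. A7 is enolisable and self-condensing. The amino group of A6 is hindered by the neighbouring benzyl group.
- **Comparison.** Up to A5 the alternative is better than the chosen plan in step count and precedent. Beyond A5 the chosen plan is better: its C3 oxygen comes from the tyrosine carboxyl and is present from the start, and its two finishing steps are standard. Overall step economy is comparable only if the nitrogen-to-oxygen exchange can be done in one or two operations.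

Key step: step 9

## Route

**Step 1**
Reactants: 1 N-Boc-D-4-hydroxyphenylglycine [(2R)-2-(tert-butoxycarbonylamino)-2-(4-hydroxyphenyl)acetic acid]
Product: 2 benzyl (2R)-2-(4-benzyloxyphenyl)-2-(tert-butoxycarbonylamino)acetate
Conditions: BnBr (2.3 equiv), K2CO3, DMF, rt → 50 °C
Reagents that add atoms: benzyl bromide, BrCc1ccccc1
Why: Carboxylate and phenoxide are both alkylated by SN2 displacement (ester alkylation and Williamson ether synthesis), while the carbamate N–H is not acidic enough to react under carbonate; erosion of the arylglycine centre would be harmless.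

**Step 2**
Reactants: 2 benzyl (2R)-2-(4-benzyloxyphenyl)-2-(tert-butoxycarbonylamino)acetate
Product: 3 (2R)-2-(4-benzyloxyphenyl)-2-(tert-butoxycarbonylamino)acetamide
Conditions: NH3 (7 M in MeOH), rt, sealed vessel
Reagents that add atoms: ammonia, N
Why: Ammonolysis of an ester activated by the α-aryl and α-carbamate groups should give the primary amide; the aryl benzyl ether and the Boc group do not react with ammonia.

**Step 3**
Reactants: 3 (2R)-2-(4-benzyloxyphenyl)-2-(tert-butoxycarbonylamino)acetamide
Product: 4 tert-butyl N-[(1R)-2-amino-1-(4-benzyloxyphenyl)ethyl]carbamate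
Conditions: BH3·THF (4 equiv), THF, 0 → 65 °C; then MeOH, 65 °C
Reagents that add atoms: none
Why: Borane reduces primary carboxamides to amines much faster than it attacks carbamates, and methanolysis releases the amine from its borane adduct; benzyl ether and Boc group are expected to survive.

**Step 4**
Reactants: 4 tert-butyl N-[(1R)-2-amino-1-(4-benzyloxyphenyl)ethyl]carbamate; 5 N-Fmoc-O-benzyl-L-tyrosine
Product: 6 9H-fluoren-9-ylmethyl N-[(2S)-3-(4-benzyloxyphenyl)-1-{[(2R)-2-(4-benzyloxyphenyl)-2-(tert-butoxycarbonylamino)ethyl]amino}-1-oxopropan-2-yl]carbamate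
Conditions: N,N'-diisopropylcarbodiimide (DIC), HOBt, DCM/DMF, 0 °C → rt
Reagents that add atoms: none
Why: Carbodiimide/HOBt amide coupling of a urethane-protected amino acid with the only free amine of 4, an unhindered primary CH2NH2 group.

**Step 5**
Reactants: 6 Fmoc-protected amide from step 4
Product: 7 tert-butyl N-[(1R)-2-{[(2S)-2-amino-3-(4-benzyloxyphenyl)propanoyl]amino}-1-(4-benzyloxyphenyl)ethyl]carbamate
Conditions: piperidine (20% v/v), DMF, rt
Reagents that add atoms: none
Why: Base-induced E1cB cleavage of the fluorenylmethyl carbamate with trapping of dibenzofulvene by piperidine; the Boc group and the benzyl ethers are inert, which is the point of the Fmoc/Boc pairing.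

**Step 6**
Reactants: 7 tert-butyl N-[(1R)-2-{[(2S)-2-amino-3-(4-benzyloxyphenyl)propanoyl]amino}-1-(4-benzyloxyphenyl)ethyl]carbamate; 8 triethyl orthoformate
Product: 9 tert-butyl N-[(1R)-2-[4-(4-benzyloxybenzyl)-5-oxo-4,5-dihydro-1H-imidazol-1-yl]-1-(4-benzyloxyphenyl)ethyl]carbamate (C4 epimers)
Conditions: HC(OEt)3 (5 equiv), AcOH (cat.), toluene, 110 °C, Ar; crude product used directly
Reagents that add atoms: none
Why: Cyclocondensation of an α-amino amide with an orthoester: the primary amine forms a formimidate, the amide nitrogen closes the ring and ethanol is lost, the established route to 4H-imidazol-5-ones. The labile C4 centre may epimerise, which is irrelevant, and the product is kept under argon because the C4–H is prone to autoxidation.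

**Step 7**
Reactants: 9 tert-butyl N-[(1R)-2-[4-(4-benzyloxybenzyl)-5-oxo-4,5-dihydro-1H-imidazol-1-yl]-1-(4-benzyloxyphenyl)ethyl]carbamate
Product: 10 tert-butyl N-[(1R)-2-[5-benzyloxy-4-(4-benzyloxybenzyl)-1H-imidazol-1-yl]-1-(4-benzyloxyphenyl)ethyl]carbamate
Conditions: Cs2CO3 (1.5 equiv), BnOTs (1.1 equiv), DMF, 0 °C → rt, Ar
Reagents that add atoms: benzyl p-toluenesulfonate, Cc1ccc(cc1)S(=O)(=O)OCc1ccccc1
Why: Deprotonation at C4 gives an aromatic imidazol-5-olate, an ambident anion; a hard sulfonate leaving group, the caesium counter-ion and a dipolar aprotic solvent should steer alkylation to oxygen, as in the O-alkylation of other hydroxy-azole tautomers. The product is an aromatic imidazole and the C4 stereocentre is removed; a small excess of electrophile limits quaternisation at N3.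

**Step 8**
Reactants: 10 tert-butyl N-[(1R)-2-[5-benzyloxy-4-(4-benzyloxybenzyl)-1H-imidazol-1-yl]-1-(4-benzyloxyphenyl)ethyl]carbamate
Product: 11 (1R)-2-[5-benzyloxy-4-(4-benzyloxybenzyl)-1H-imidazol-1-yl]-1-(4-benzyloxyphenyl)ethan-1-amine
Conditions: TFA/DCM (1:4), 0 °C → rt; aq. NaHCO3 work-up
Reagents that add atoms: none
Why: Acidolysis of the tert-butyl carbamate; the benzyl ethers tolerate trifluoroacetic acid, and the alkoxy-imidazole is protonated at N3 and not at C4, so its enol ether should not be cleaved.

**Step 9**
Reactants: 11 (1R)-2-[5-benzyloxy-4-(4-benzyloxybenzyl)-1H-imidazol-1-yl]-1-(4-benzyloxyphenyl)ethan-1-amine; 12 phenylacetaldehyde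
Product: 14 (6R,8S)-8-benzyl-3-benzyloxy-2-(4-benzyloxybenzyl)-6-(4-benzyloxyphenyl)-5,6,7,8-tetrahydroimidazo[1,2-a]pyrazine, via aldimine 13 (not isolated)
Conditions: 4 Å MS, DCM, rt, 2 h; then TFA (1.1 equiv), 0 → 40 °C, Ar
Reagents that add atoms: none
Why: Proposed new method: condensation of the primary amine of 11 with 12 over molecular sieves should give aldimine 13, and one equivalent of acid then shares a proton between the imine nitrogen and imidazole N3, so that the protomer with a free imidazole and an N7=C8 iminium ion is available. The unsubstituted imidazole carbon (the future C8a) attacks the iminium carbon; the σ-complex is stabilised as an oxocarbenium ion at the benzyloxy-bearing carbon and as an iminium ion at the ring nitrogen, and loss of the C–H proton restores the aromatic imidazole, while an ylide pathway (N3-protonated imidazolium deprotonated at the same carbon) would form the same bond. The closest known reaction type is the Pictet–Spengler cyclisation of 1-(2-aminoaryl)imidazoles with aldehydes at imidazole C2 to imidazo[1,2-a]quinoxalines, and more remotely that of N-(2-aminoethyl)pyrroles and tryptamines; new here is the aliphatic amine tether on an alkoxy-imidazole. The six-membered ring closes in the 6-endo-trig mode, both atoms of the C=N bond ending up in the ring. The new stereocentre C8 is controlled by the existing C6 centre, and reversible closure should favour the 6,8-cis isomer with both substituents pseudo-equatorial; the outcome is immaterial because both centres are dehydrogenated in step 10. Regioselectivity needs no control beyond substitution, since the other two imidazole carbons are blocked and attack at either would be reversible for lack of a proton to lose. The step needs chemoselectivity for iminium capture over enamine formation and self-aldol reaction of the enolisable aldehyde, which pre-forming the imine at room temperature and adding the acid cold should secure.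

**Step 10**
Reactants: 14 (6R,8S)-8-benzyl-3-benzyloxy-2-(4-benzyloxybenzyl)-6-(4-benzyloxyphenyl)-5,6,7,8-tetrahydroimidazo[1,2-a]pyrazine
Product: 15 8-benzyl-3-benzyloxy-2-(4-benzyloxybenzyl)-6-(4-benzyloxyphenyl)imidazo[1,2-a]pyrazine
Conditions: activated MnO2 (15 equiv), toluene, 90 °C
Reagents that add atoms: none
Why: Oxidative aromatisation of a saturated aza-ring, as in the conversion of tetrahydro-β-carbolines into β-carbolines: the secondary amine is oxidised to an imine conjugated with the arene or the imidazole, tautomerisation exposes a second oxidisable position, and the second dehydrogenation is driven by formation of the ten-π-electron aromatic bicycle. Both stereocentres disappear.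

**Step 11**
Reactants: 15 8-benzyl-3-benzyloxy-2-(4-benzyloxybenzyl)-6-(4-benzyloxyphenyl)imidazo[1,2-a]pyrazine
Product: 16 coelenterazine [8-benzyl-2-(4-hydroxybenzyl)-6-(4-hydroxyphenyl)imidazo[1,2-a]pyrazin-3(7H)-one]
Conditions: H2 (1 atm), 10% Pd/C, EtOAc/MeOH, rt; filtration and concentration under Ar
Reagents that add atoms: none
Why: Hydrogenolysis of two aryl benzyl ethers and one heteroaryl benzyl ether; the liberated 3-hydroxy compound tautomerises to the 3(7H)-one. Neutral conditions and exclusion of oxygen during isolation should protect the enol from autoxidation.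

## Compound list

1 | N-Boc-D-4-hydroxyphenylglycine | CC(C)(C)OC(=O)N[C@H](c1ccc(O)cc1)C(=O)O | starting material
2 | benzyl (2R)-2-(4-benzyloxyphenyl)-2-(tert-butoxycarbonylamino)acetate | CC(C)(C)OC(=O)N[C@H](c1ccc(OCc2ccccc2)cc1)C(=O)OCc1ccccc1 | intermediate
3 | (2R)-2-(4-benzyloxyphenyl)-2-(tert-butoxycarbonylamino)acetamide | CC(C)(C)OC(=O)N[C@H](c1ccc(OCc2ccccc2)cc1)C(N)=O | intermediate
4 | tert-butyl N-[(1R)-2-amino-1-(4-benzyloxyphenyl)ethyl]carbamate | CC(C)(C)OC(=O)N[C@H](c1ccc(OCc2ccccc2)cc1)CN | intermediate
5 | N-Fmoc-O-benzyl-L-tyrosine | O=C(O)[C@H](Cc1ccc(OCc2ccccc2)cc1)NC(=O)OCC1c2ccccc2-c2ccccc21 | starting material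
6 | 9H-fluoren-9-ylmethyl N-[(2S)-3-(4-benzyloxyphenyl)-1-{[(2R)-2-(4-benzyloxyphenyl)-2-(tert-butoxycarbonylamino)ethyl]amino}-1-oxopropan-2-yl]carbamate | CC(C)(C)OC(=O)N[C@H](c1ccc(OCc2ccccc2)cc1)CNC(=O)[C@H](Cc1ccc(OCc2ccccc2)cc1)NC(=O)OCC1c2ccccc2-c2ccccc21 | intermediate
7 | tert-butyl N-[(1R)-2-{[(2S)-2-amino-3-(4-benzyloxyphenyl)propanoyl]amino}-1-(4-benzyloxyphenyl)ethyl]carbamate | CC(C)(C)OC(=O)N[C@H](c1ccc(OCc2ccccc2)cc1)CNC(=O)[C@@H](N)Cc1ccc(OCc2ccccc2)cc1 | intermediate
8 | triethyl orthoformate | CCOC(OCC)OCC | starting material
9 | tert-butyl N-[(1R)-2-[4-(4-benzyloxybenzyl)-5-oxo-4,5-dihydro-1H-imidazol-1-yl]-1-(4-benzyloxyphenyl)ethyl]carbamate (C4 epimers, configurationally labile) | CC(C)(C)OC(=O)N[C@H](c1ccc(OCc2ccccc2)cc1)CN1C=NC(Cc2ccc(OCc3ccccc3)cc2)C1=O | intermediate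
10 | tert-butyl N-[(1R)-2-[5-benzyloxy-4-(4-benzyloxybenzyl)-1H-imidazol-1-yl]-1-(4-benzyloxyphenyl)ethyl]carbamate | CC(C)(C)OC(=O)N[C@H](c1ccc(OCc2ccccc2)cc1)Cn1cnc(Cc2ccc(OCc3ccccc3)cc2)c1OCc1ccccc1 | intermediate
11 | (1R)-2-[5-benzyloxy-4-(4-benzyloxybenzyl)-1H-imidazol-1-yl]-1-(4-benzyloxyphenyl)ethan-1-amine | N[C@H](c1ccc(OCc2ccccc2)cc1)Cn1cnc(Cc2ccc(OCc3ccccc3)cc2)c1OCc1ccccc1 | intermediate
12 | phenylacetaldehyde | O=CCc1ccccc1 | starting material
13 | (E)-N-[(1R)-2-[5-benzyloxy-4-(4-benzyloxybenzyl)-1H-imidazol-1-yl]-1-(4-benzyloxyphenyl)ethyl]-2-phenylethan-1-imine | c1ccccc1C/C=N/[C@H](c1ccc(OCc2ccccc2)cc1)Cn1cnc(Cc2ccc(OCc3ccccc3)cc2)c1OCc1ccccc1 | intermediate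
14 | (6R,8S)-8-benzyl-3-benzyloxy-2-(4-benzyloxybenzyl)-6-(4-benzyloxyphenyl)-5,6,7,8-tetrahydroimidazo[1,2-a]pyrazine (cis) | N1[C@H](c2ccc(OCc3ccccc3)cc2)Cn2c(nc(Cc3ccc(OCc4ccccc4)cc3)c2OCc2ccccc2)[C@@H]1Cc1ccccc1 | intermediate
15 | 8-benzyl-3-benzyloxy-2-(4-benzyloxybenzyl)-6-(4-benzyloxyphenyl)imidazo[1,2-a]pyrazine | c1ccccc1Cc1nc(-c2ccc(OCc3ccccc3)cc2)cn2c(OCc3ccccc3)c(Cc3ccc(OCc4ccccc4)cc3)nc12 | intermediate
16 | coelenterazine, 8-benzyl-2-(4-hydroxybenzyl)-6-(4-hydroxyphenyl)imidazo[1,2-a]pyrazin-3(7H)-one | O=c1c(Cc2ccc(O)cc2)nc2c(Cc3ccccc3)[nH]c(-c3ccc(O)cc3)cn1-2 | target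

## Step count and least certain steps

Total step count: 11. Longest linear sequence: 11 steps (1 to 16); compounds 5, 8 and 12 enter as commercial materials.

**Step 9 (key step, the only step beyond precedent).** The most likely failure is that ring closure does not occur: protonation at N3 deactivates the imidazole, while the imine drifts to its conjugated enamine and the aldehyde is consumed by self-condensation. Fallback by known chemistry, setting out from 10 and returning at 14: the C8–C8a bond is made by lithiation and the benzyl group is added afterwards.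
- Double deprotonation of 10 (n-BuLi, 2.2 equiv, THF, −78 °C; carbamate N–H first, then imidazole C2–H) and quenching with DMF should give tert-butyl N-[(1R)-2-[5-benzyloxy-4-(4-benzyloxybenzyl)-2-formyl-1H-imidazol-1-yl]-1-(4-benzyloxyphenyl)ethyl]carbamate F1.
- Removal of the carbamate (TFA/DCM, then NaHCO3) frees the amine, which should condense with the neighbouring aldehyde to the cyclic aldimine (6R)-3-benzyloxy-2-(4-benzyloxybenzyl)-6-(4-benzyloxyphenyl)-5,6-dihydroimidazo[1,2-a]pyrazine F2.
- Addition of BnMgCl (THF, −78 → 0 °C) to the C8=N7 bond should give 14 as either C8 epimer, both of which serve in step 10.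

**Step 7.** The risk is poor site selectivity of the ambident anion, with benzylation at C4 (a quaternary imidazolone) or at N3 competing with the desired attack through oxygen. Fallback from 9 back to 10: a Mitsunobu etherification with benzyl alcohol (PPh3, diisopropyl azodicarboxylate, THF, 0 °C), in which the electrophile is an alkoxyphosphonium ion and the hydroxy-imidazole tautomer reacts as an oxygen acid; this is a change from enolate alkylation to redox condensation. No new compound is made (F0).

**Step 10.** The risk is stalling at the dihydro stage, or oxidation at the doubly activated benzylic methylene groups on C2 and C8 on prolonged heating with a large excess of oxidant. Fallback from 14 back to 15 by an ionic, stepwise sequence.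
- N-Chlorination (N-chlorosuccinimide, DCM, 0 °C) should give (6R,8S)-8-benzyl-3-benzyloxy-2-(4-benzyloxybenzyl)-6-(4-benzyloxyphenyl)-7-chloro-5,6,7,8-tetrahydroimidazo[1,2-a]pyrazine F3.
- Dehydrochlorination with DBU should give the conjugated imine (6R)-8-benzyl-3-benzyloxy-2-(4-benzyloxybenzyl)-6-(4-benzyloxyphenyl)-5,6-dihydroimidazo[1,2-a]pyrazine F4.
- F4 needs only one further, aromatisation-driven dehydrogenation (DDQ, 1 equiv, dioxane, rt) to reach 15.

**Step 11.** The risk is over-reduction of the pyrazine ring on the catalyst, or autoxidation of the liberated enol during filtration and concentration. Fallback from 15 to 16: non-reductive cleavage of the three benzyl ethers with BCl3 and pentamethylbenzene as cation scavenger (DCM, −78 °C, methanol quench under Ar), which avoids both the metal surface and the filtration in air. No new compound is made (F0).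

**Step 3.** The risk is slow reduction of the primary amide, with partial reduction or loss of the carbamate and incomplete release of the amine from boron. Fallback from 2 back to 4 without an amide reduction.
- LiBH4 (THF, 0 °C → rt) reduces the benzyl ester to tert-butyl N-[(1R)-1-(4-benzyloxyphenyl)-2-hydroxyethyl]carbamate F5.
- A Mitsunobu reaction with phthalimide (PPh3, diisopropyl azodicarboxylate) gives tert-butyl N-[(1R)-1-(4-benzyloxyphenyl)-2-(1,3-dioxoisoindolin-2-yl)ethyl]carbamate F6.
- Hydrazinolysis (N2H4·H2O, EtOH, 60 °C) frees the primary amine 4.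

## Further compounds

F1 | step 9 | tert-butyl N-[(1R)-2-[5-benzyloxy-4-(4-benzyloxybenzyl)-2-formyl-1H-imidazol-1-yl]-1-(4-benzyloxyphenyl)ethyl]carbamate | CC(C)(C)OC(=O)N[C@H](c1ccc(OCc2ccccc2)cc1)Cn1c(C=O)nc(Cc2ccc(OCc3ccccc3)cc2)c1OCc1ccccc1
F2 | step 9 | (6R)-3-benzyloxy-2-(4-benzyloxybenzyl)-6-(4-benzyloxyphenyl)-5,6-dihydroimidazo[1,2-a]pyrazine | N1=Cc2nc(Cc3ccc(OCc4ccccc4)cc3)c(OCc3ccccc3)n2C[C@H]1c1ccc(OCc2ccccc2)cc1
F0 | step 7 | none | none
F3 | step 10 | (6R,8S)-8-benzyl-3-benzyloxy-2-(4-benzyloxybenzyl)-6-(4-benzyloxyphenyl)-7-chloro-5,6,7,8-tetrahydroimidazo[1,2-a]pyrazine | ClN1[C@H](c2ccc(OCc3ccccc3)cc2)Cn2c(nc(Cc3ccc(OCc4ccccc4)cc3)c2OCc2ccccc2)[C@@H]1Cc1ccccc1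
F4 | step 10 | (6R)-8-benzyl-3-benzyloxy-2-(4-benzyloxybenzyl)-6-(4-benzyloxyphenyl)-5,6-dihydroimidazo[1,2-a]pyrazine | N1=C(Cc2ccccc2)c2nc(Cc3ccc(OCc4ccccc4)cc3)c(OCc3ccccc3)n2C[C@H]1c1ccc(OCc2ccccc2)cc1
F0 | step 11 | none | none
F5 | step 3 | tert-butyl N-[(1R)-1-(4-benzyloxyphenyl)-2-hydroxyethyl]carbamate | CC(C)(C)OC(=O)N[C@H](c1ccc(OCc2ccccc2)cc1)CO
F6 | step 3 | tert-butyl N-[(1R)-1-(4-benzyloxyphenyl)-2-(1,3-dioxoisoindolin-2-yl)ethyl]carbamate | CC(C)(C)OC(=O)N[C@H](c1ccc(OCc2ccccc2)cc1)CN1C(=O)c2ccccc2C1=O
A1 | alternative 1 | 2-[(S)-1-(Boc-amino)-2-phenylethyl]-4-(4-hydroxybenzyl)-1-{[2-(4-hydroxyphenyl)-1,3-dioxolan-2-yl]methyl}-1H-imidazol-5(4H)-one | CC(C)(C)OC(=O)N[C@@H](Cc1ccccc1)C1=N[C@@H](Cc2ccc(O)cc2)C(=O)N1CC1(c2ccc(O)cc2)OCCO1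
A2 | alternative 1 | N-Boc-L-phenylalanyl-L-tyrosine N-{[2-(4-hydroxyphenyl)-1,3-dioxolan-2-yl]methyl}amide | CC(C)(C)OC(=O)N[C@@H](Cc1ccccc1)C(=O)N[C@@H](Cc1ccc(O)cc1)C(=O)NCC1(c2ccc(O)cc2)OCCO1
A3 | alternative 2 | coelenterazine bis(aryl acetate) | O=c1c(Cc2ccc(OC(C)=O)cc2)nc2c(Cc3ccccc3)[nH]c(-c3ccc(OC(C)=O)cc3)cn1-2
A4 | alternative 2 | 5-(4-acetoxyphenyl)-1-[3-(4-acetoxyphenyl)-2-azidopropanoyl]-3-benzylpyrazin-2(1H)-one | CC(=O)Oc1ccc(CC(N=[N+]=[N-])C(=O)n2cc(-c3ccc(OC(C)=O)cc3)nc(Cc3ccccc3)c2=O)cc1
A5 | alternative 3 | 8-benzyl-3-(tert-butylamino)-2-(4-hydroxybenzyl)-6-(4-hydroxyphenyl)imidazo[1,2-a]pyrazine | CC(C)(C)Nc1c(Cc2ccc(O)cc2)nc2c(Cc3ccccc3)nc(-c3ccc(O)cc3)cn12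
A6 | alternative 3 | coelenteramine, 3-benzyl-5-(4-hydroxyphenyl)pyrazin-2-amine | Nc1ncc(-c2ccc(O)cc2)nc1Cc1ccccc1
A7 | alternative 3 | 4-hydroxyphenylacetaldehyde | O=CCc1ccc(O)cc1
A8 | alternative 3 | tert-butyl isocyanide | [C-]#[N+]C(C)(C)C
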